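**Plan** (cembrane locants: ring C1–C14; C15/C16 = lactone CH/C=O; C17, C18, C20 = methyls on C15, C4, C12; C19 = exo-methylene on C8)
1. Cuts: epoxide O off C11/C12 and CH3 off C15; a carboxyl is added to C14, and the C13–C14 bond is then cut by a retro-Ireland–Claisen shift to a 14-membered lactone C14–C(=O)–O–C11 carrying an isopropenyl group (C12, C13, C20); this lactone is cut at C7–C8 (Nozaki–Hiyama–Kishi) and at the ester C–O into δ-lactone acid 18 (C1–C7) and bromodienol 6 (C8–C13).
2. Enabling feature: C13 is allylic to the C11=C12 olefin hidden in the epoxide, so C14–C13–C12(Me)=C11 is the γ,δ-unsaturated-acid array of a Claisen product; the 14-membered carbocycle and a 14-membered allylic lactone are [3,3] isomers, so an easy ring closure (ester, then C7–C8) is converted into the C13–C14 bond with the E olefin set by the chair.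
3. Forward order: δ-lactone (step 8), 14-membered lactone (steps 9–13), carbocycle by the [3,3] shift (step 17), decarboxylation, C15 methylation, epoxide last (step 21).
4. Stereochemistry: C4 and C3 from a Sharpless epoxide opened with inversion at C3 by the carboxylate; C1 from the 4,6-cis (diequatorial) preference when one of two identical CH2CO2H arms lactonises; C7 from CBS reduction; C15 from trans alkylation of the lactone enolate; C11/C12 from Shi epoxidation; the carbinol centre at C11 and the carboxyl-bearing C14 are both erased.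

Key step: step 17

Remark: 7 (otherwise one step from pent-4-yn-1-ol), 12 (otherwise from cyclopent-3-en-1-ol) and both enantiomers of the Shi ketone are taken as purchasable; the C11 configuration of 6 has no bearing on the target and (R) is chosen arbitrarily.

**Step 1**
Reactants: 1 N-methoxy-N-methylacetamide; 2 2,3-dibromoprop-1-ene
Product: 3 4-bromo-N-methoxy-N-methylpent-4-enamide
Conditions: LiN(iPr)2 (LDA), THF, −78 °C; then 2, −78 → −30 °C
Reagents that add atoms: none
Why: Enolate alkylation: the lithium enolate of the Weinreb acetamide displaces the allylic bromide (SN2), the vinylic bromide being inert, which joins C10–C11 to C9–C8(Br)=C19.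

**Step 2**
Reactants: 3 4-bromo-N-methoxy-N-methylpent-4-enamide; 4 isopropenylmagnesium bromide
Product: 5 6-bromo-2-methylhepta-1,6-dien-3-one
Conditions: THF, −20 → 0 °C; inverse quench into cold 1 M HCl
Reagents that add atoms: none
Why: Weinreb ketone synthesis: the magnesium-chelated tetrahedral adduct survives until the acidic quench, so one isopropenyl group (C12, C13, C20) is delivered and the released amine cannot add to the enone.

**Step 3**
Reactants: 5 6-bromo-2-methylhepta-1,6-dien-3-one
Product: 6 (3R)-6-bromo-2-methylhepta-1,6-dien-3-ol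
Conditions: (S)-Me-CBS oxazaborolidine (0.2 equiv), catecholborane, toluene, −78 °C
Reagents that add atoms: none
Why: Corey–Bakshi–Shibata reduction: with the isopropenyl group as the large substituent the (S)-catalyst should give the (R)-carbinol; this centre (C11) becomes sp2 in step 17 and is made uniform only so that single diastereomers are carried.

**Step 4**
Reactants: 7 tert-butyldimethyl(pent-4-yn-1-yloxy)silane
Product: 9 (2E)-6-(tert-butyldimethylsilyloxy)-3-methylhex-2-en-1-ol, via vinylalane 8 (not isolated)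
Conditions: AlMe3, ZrCp2Cl2 (cat.), CH2Cl2, 0 °C → rt; then n-BuLi, THF, −30 °C; (CH2O)n, rt
Reagents that add atoms: trimethylaluminium, C[Al](C)C; formaldehyde (as paraformaldehyde), C=O
Why: Negishi zirconium-catalysed carboalumination adds Me–Al syn across the terminal alkyne (methyl C18 on C4) and the derived alanate is hydroxymethylated with retention, which fixes the E geometry of C3=C4 and installs C2.

**Step 5**
Reactants: 9 (2E)-6-(tert-butyldimethylsilyloxy)-3-methylhex-2-en-1-ol
Product: 10 [(2S,3S)-3-[3-(tert-butyldimethylsilyloxy)propyl]-3-methyloxiran-2-yl]methanol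
Conditions: Ti(OiPr)4 (10 mol %), L-(+)-diethyl tartrate, t-BuOOH, 4 Å molecular sieves, CH2Cl2, −20 °C
Reagents that add atoms: tert-butyl hydroperoxide, CC(C)(C)OO
Why: Sharpless asymmetric epoxidation: with the L-(+)-tartrate the E-allylic alcohol should give the (2S,3S)-epoxide, as geraniol does, which fixes C4 (S) and sets C3 as the centre to be inverted in step 8.

**Step 6**
Reactants: 10 [(2S,3S)-3-[3-(tert-butyldimethylsilyloxy)propyl]-3-methyloxiran-2-yl]methanol
Product: 11 [(2S,3S)-3-[3-(tert-butyldimethylsilyloxy)propyl]-3-methyloxiran-2-yl]methyl 4-methylbenzenesulfonate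
Conditions: TsCl, Et3N, DMAP (cat.), CH2Cl2, 0 °C
Reagents that add atoms: 4-toluenesulfonyl chloride, Cc1ccc(cc1)S(Cl)(=O)=O
Why: Sulfonylation of the primary alcohol turns C2 into an electrophile without touching the epoxide.

**Step 7**
Reactants: 11 epoxy tosylate; 12 4-bromocyclopent-1-ene
Product: 15 tert-butyl{3-[(2S,3S)-3-(cyclopent-3-en-1-ylmethyl)-2-methyloxiran-2-yl]propoxy}dimethylsilane, via cyclopent-3-enyllithium 13 (not isolated), via lithium dicyclopent-3-enylcuprate 14 (not isolated)
Conditions: 12, t-BuLi (2 equiv), Et2O, −78 °C; CuI (0.5 equiv), −40 °C; then 11, −40 → −10 °C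
Reagents that add atoms: none
Why: SN2 displacement of a primary epoxy tosylate by a lithium dialkylcuprate, a coupling known to leave an adjacent trisubstituted epoxide intact, forms C1–C2; the cyclopentene is a masked, still symmetric glutaric acid (C14, C15 and the two future carboxyl carbons).

**Step 8**
Reactants: 15 cyclopentenylmethyl epoxide
Product: 18 2-[(4S,6R)-6-[(2S)-5-(tert-butyldimethylsilyloxy)-2-hydroxypentan-2-yl]-2-oxotetrahydropyran-4-yl]acetic acid, via dialdehyde 16 (not isolated), via epoxy diacid 17 (not isolated)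
Conditions: O3, CH2Cl2, −78 °C; PPh3; then NaClO2, NaH2PO4, 2-methyl-2-butene, t-BuOH/H2O, 0 °C → rt; then PPTS (cat.), CH2Cl2, rt → 40 °C
Reagents that add atoms: ozone, [O-][O+]=O; sodium chlorite, [Na+].[O-]Cl=O
Why: Ozonolysis and Pinnick oxidation unveil the glutaric diacid, one arm of which opens the epoxide 6-exo at the secondary carbon (inversion at C3, C4–O retained) to the δ-lactone; of the two diastereotopic arms the one that leaves the other equatorial (4,6-cis) should be preferred in the chair transition state and also at equilibrium (acid-mediated exchange through the glutaric anhydride), which sets C1.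

**Step 9**
Reactants: 18 δ-lactone acid; 6 (3R)-6-bromo-2-methylhepta-1,6-dien-3-ol
Product: 19 (3R)-6-bromo-2-methylhepta-1,6-dien-3-yl 2-[(4S,6R)-6-[(2S)-5-(tert-butyldimethylsilyloxy)-2-hydroxypentan-2-yl]-2-oxotetrahydropyran-4-yl]acetate
Conditions: DCC, DMAP (cat.), CH2Cl2, 0 °C → rt
Reagents that add atoms: none
Why: Steglich esterification of the single free acid with the secondary allylic alcohol (the tertiary C4 hydroxyl is too hindered to compete) installs the C14–C(=O)–O–C11 allyl ester that is rearranged in step 17.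

**Step 10**
Reactants: 19 hydroxy ester
Product: 20 (3R)-6-bromo-2-methylhepta-1,6-dien-3-yl 2-[(4S,6R)-6-[(2S)-2,5-bis(tert-butyldimethylsilyloxy)pentan-2-yl]-2-oxotetrahydropyran-4-yl]acetate
Conditions: TBSOTf, 2,6-lutidine, CH2Cl2, −78 → 0 °C
Reagents that add atoms: tert-butyldimethylsilyl trifluoromethanesulfonate, CC(C)(C)[Si](C)(C)OS(=O)(=O)C(F)(F)F
Why: Silylation of the tertiary C4 alcohol with the silyl triflate prevents lactol formation with the C7 aldehyde of step 12 and removes the only acidic OH before the enolate steps.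

**Step 11**
Reactants: 20 bis-silyl ether
Product: 21 (3R)-6-bromo-2-methylhepta-1,6-dien-3-yl 2-[(4S,6R)-6-[(2S)-2-(tert-butyldimethylsilyloxy)-5-hydroxypentan-2-yl]-2-oxotetrahydropyran-4-yl]acetate
Conditions: HF·pyridine, pyridine, THF, 0 °C
Reagents that add atoms: none
Why: Fluoride-mediated desilylation is much faster for the primary than for the tertiary TBS ether, so only C7–OH should be freed.

**Step 12**
Reactants: 21 primary alcohol
Product: 22 (3R)-6-bromo-2-methylhepta-1,6-dien-3-yl 2-[(4S,6R)-6-[(2S)-2-(tert-butyldimethylsilyloxy)-5-oxopentan-2-yl]-2-oxotetrahydropyran-4-yl]acetate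
Conditions: Dess–Martin periodinane, NaHCO3, CH2Cl2, rt
Reagents that add atoms: none
Why: Dess–Martin oxidation gives the aldehyde under buffered conditions that leave the lactone, the allyl ester and the vinyl bromide untouched.

**Step 13**
Reactants: 22 bromo aldehyde
Product: 23 bicyclic bis-lactone alcohol (14-membered lactone C1–C11/O/C=O/C14 bridged by the δ-lactone; 7-hydroxy as both epimers; 8-methylene; 4-O-TBS; 11-isopropenyl; 1S,3R,4S,11R)
Conditions: CrCl2 (6 equiv), NiCl2 (2 mol %), DMSO/THF, rt, 2 mM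
Reagents that add atoms: none
Why: Nozaki–Hiyama–Kishi reaction: nickel-catalysed formation of the alkenylchromium species from the 2-bromoalkene and its chemoselective addition to the aldehyde closes the 14-membered lactone at C7–C8 and creates the 2-methylene carbinol; the C7 configuration is left open because steps 14 and 15 reset it.

**Step 14**
Reactants: 23 macrolactone alcohol (C7 epimers)
Product: 24 macrolactone enone (7-oxo-8-methylene)
Conditions: Dess–Martin periodinane, NaHCO3, CH2Cl2, 0 °C → rt
Reagents that add atoms: none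
Why: Dess–Martin oxidation of the allylic alcohol converges both C7 epimers on one α-methylene ketone.

**Step 15**
Reactants: 24 macrolactone enone
Product: 25 (7S)-macrolactone alcohol
Conditions: (R)-Me-CBS oxazaborolidine (0.5 equiv), catecholborane, toluene, −78 °C
Reagents that add atoms: none
Why: Corey–Bakshi–Shibata reduction under reagent control: with the 1,1-disubstituted vinyl group as the large substituent the (R)-catalyst should give the 7S alcohol, the ester carbonyls and the olefins being inert at −78 °C.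

**Step 16**
Reactants: 25 (7S)-macrolactone alcohol
Product: 26 4,7-bis-O-TBS macrolactone
Conditions: TBSOTf, 2,6-lutidine, CH2Cl2, −78 °C
Reagents that add atoms: tert-butyldimethylsilyl trifluoromethanesulfonate, CC(C)(C)[Si](C)(C)OS(=O)(=O)C(F)(F)F
Why: Silylation of C7–OH leaves no acidic hydrogen other than the two ester α-CH2 groups.

**Step 17**
Reactants: 26 4,7-bis-O-TBS macrolactone
Product: 28 14-membered carbocyclic C14-carboxylic acid with E-C11=C12 (1R,3R,4S,7S,14R), via bis(silyl ketene acetal) 27 (not isolated)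
Conditions: LiN(iPr)2 (LDA, 3 equiv), TMSCl/Et3N, THF, −78 °C; then rt → 50 °C; aq. citric acid
Reagents that add atoms: none
Why: LDA in the presence of TMSCl converts both lactone carbonyls of 26 into silyl ketene acetals (27), of which only the 14-membered one is an O-allyl ketene acetal (C14=C(OSi)–O–C11–C12(Me)=C13), and on warming it undergoes the concerted [3,3]-sigmatropic shift that forms C13–C14 and breaks C11–O. The closest known reaction type is the Ireland–Claisen rearrangement of alkenyl-substituted lactones to cycloalkenecarboxylic acids (macrolide-to-carbocycle conversion). The 14-membered carbocycle closes by this sigmatropic transposition of the 14-membered lactone through a six-membered chair array embedded in the ring, the exocyclic isopropenyl group becoming the endocyclic olefin, so no ionic exo or endo closure is involved. The one new stereocentre, C14, is fixed by the C11 carbinol configuration and the ketene acetal geometry through the chair (14R expected) but is of no consequence, since step 18 removes the carboxyl. The selectivity that matters is the E geometry of C11=C12, which should be secured by the chair in which C10 sits equatorial at C11 away from the silyloxy group, the ten-carbon tether C1–C10 being long enough to span the 1,4-positions without forcing a boat. Side reactions are limited by design: the δ-lactone ketene acetal has no allyl partner and no stereocentre at C15 yet and reverts on hydrolysis, and neither enolate can reach the other carbonyl except through a four-membered ring.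

**Step 18**
Reactants: 28 carbocyclic C14-carboxylic acid
Product: 30 decarboxylated carbocycle (C14H2; 1R,3R,4S,7S), via thiohydroxamate ester 29 (not isolated)
Conditions: DCC, 1-hydroxypyridine-2(1H)-thione, DMAP (cat.), CH2Cl2, rt, dark; then t-BuSH, hν (tungsten lamp), rt
Reagents that add atoms: none
Why: Barton reductive decarboxylation: the C14 radical released from the thiohydroxamate ester should be quenched by the thiol faster than it can cyclise or abstract hydrogen across the ring, which removes the helper carboxyl and leaves C14 as CH2.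

**Step 19**
Reactants: 30 decarboxylated carbocycle
Product: 31 (15S)-15-methyl lactone (1R,3R,4S,7S,15S; 4,7-bis-O-TBS)
Conditions: LiN(iPr)2 (LDA, 1.2 equiv), THF, −78 °C; MeI, DMPU, −78 → −40 °C
Reagents that add atoms: iodomethane, CI
Why: Lactone enolate alkylation: the δ-lactone is the only enolisable carbonyl and iodomethane should add anti to the adjacent C1 substituent to give the 15S (3,4-trans, all-equatorial) lactone, which is also the thermodynamic epimer, so a base equilibration would correct any cis isomer.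

**Step 20**
Reactants: 31 (15S)-15-methyl lactone
Product: 32 4,7-diol (11,12-deoxy target; E-C11=C12)
Conditions: HF (48% aq.), MeCN, 0 °C → rt
Reagents that add atoms: none
Why: Acidic fluoride desilylation removes the secondary and the hindered tertiary TBS ethers before the acid-sensitive epoxide is present.

**Step 21**
Reactants: 32 4,7-diol
Product: 33 (1R,3R,4S,7S,11S,12S,15S)-11,12-epoxy-4,7-dihydroxycembr-8(19)-en-16,3-olide (target)
Conditions: L-fructose-derived Shi ketone (0.3–1 equiv), Oxone (2KHSO5·KHSO4·K2SO4), K2CO3, Bu4NHSO4, MeCN/CH2(OMe)2/aq. Na2EDTA buffer (pH ≈ 9–10), −5 → 0 °C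
Reagents that add atoms: potassium peroxymonosulfate, [K+].[O-]S(=O)(=O)OO
Why: Shi epoxidation: the chiral dioxirane should react with the electron-rich trisubstituted E-olefin far faster than with the 1,1-disubstituted one, and the L-fructose-derived ketone should give the (11S,12S)-epoxide under catalyst control (the D-fructose ketone gives R,R-epoxides from E-olefins).

**Compound list**
1 | N-methoxy-N-methylacetamide | CC(=O)N(C)OC | starting material
2 | 2,3-dibromoprop-1-ene | C=C(Br)CBr | starting material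
3 | 4-bromo-N-methoxy-N-methylpent-4-enamide | C=C(Br)CCC(=O)N(C)OC | intermediate
4 | isopropenylmagnesium bromide | C=C(C)[Mg]Br | starting material
5 | 6-bromo-2-methylhepta-1,6-dien-3-one | C=C(C)C(=O)CCC(Br)=C | intermediate
6 | (3R)-6-bromo-2-methylhepta-1,6-dien-3-ol | C=C(C)[C@H](O)CCC(Br)=C | intermediate
7 | tert-butyldimethyl(pent-4-yn-1-yloxy)silane | C#CCCCO[Si](C)(C)C(C)(C)C | starting material
8 | (E)-[5-(tert-butyldimethylsilyloxy)-2-methylpent-1-en-1-yl]dimethylalane | C[Al](C)/C=C(\C)CCCO[Si](C)(C)C(C)(C)C | intermediate (not isolated)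
9 | (2E)-6-(tert-butyldimethylsilyloxy)-3-methylhex-2-en-1-ol | OC/C=C(\C)CCCO[Si](C)(C)C(C)(C)C | intermediate
10 | [(2S,3S)-3-[3-(tert-butyldimethylsilyloxy)propyl]-3-methyloxiran-2-yl]methanol | OC[C@@H]1O[C@@]1(C)CCCO[Si](C)(C)C(C)(C)C | intermediate
11 | [(2S,3S)-3-[3-(tert-butyldimethylsilyloxy)propyl]-3-methyloxiran-2-yl]methyl 4-methylbenzenesulfonate | Cc1ccc(cc1)S(=O)(=O)OC[C@@H]1O[C@@]1(C)CCCO[Si](C)(C)C(C)(C)C | intermediate
12 | 4-bromocyclopent-1-ene | BrC1CC=CC1 | starting material
13 | cyclopent-3-en-1-yllithium | [Li]C1CC=CC1 | intermediate (not isolated)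
14 | lithium di(cyclopent-3-en-1-yl)cuprate | [Li+].C1=CCC(C1)[Cu-]C1CC=CC1 | intermediate (not isolated)
15 | tert-butyl{3-[(2S,3S)-3-(cyclopent-3-en-1-ylmethyl)-2-methyloxiran-2-yl]propoxy}dimethylsilane | C1=CCC(C1)C[C@@H]1O[C@@]1(C)CCCO[Si](C)(C)C(C)(C)C | intermediate
16 | 3-{[(2S,3S)-3-[3-(tert-butyldimethylsilyloxy)propyl]-3-methyloxiran-2-yl]methyl}pentanedial | O=CCC(CC=O)C[C@@H]1O[C@@]1(C)CCCO[Si](C)(C)C(C)(C)C | intermediate (not isolated)
17 | 3-{[(2S,3S)-3-[3-(tert-butyldimethylsilyloxy)propyl]-3-methyloxiran-2-yl]methyl}pentanedioic acid | OC(=O)CC(CC(O)=O)C[C@@H]1O[C@@]1(C)CCCO[Si](C)(C)C(C)(C)C | intermediate (not isolated)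
18 | 2-[(4S,6R)-6-[(2S)-5-(tert-butyldimethylsilyloxy)-2-hydroxypentan-2-yl]-2-oxotetrahydropyran-4-yl]acetic acid (4,6-cis) | OC(=O)C[C@@H]1C[C@@H](OC(=O)C1)[C@@](C)(O)CCCO[Si](C)(C)C(C)(C)C | intermediate
19 | (3R)-6-bromo-2-methylhepta-1,6-dien-3-yl ester of 18 | C=C(C)[C@H](OC(=O)C[C@@H]1C[C@@H](OC(=O)C1)[C@@](C)(O)CCCO[Si](C)(C)C(C)(C)C)CCC(Br)=C | intermediate
20 | tertiary O-TBS ether of 19 | C=C(C)[C@H](OC(=O)C[C@@H]1C[C@@H](OC(=O)C1)[C@@](C)(O[Si](C)(C)C(C)(C)C)CCCO[Si](C)(C)C(C)(C)C)CCC(Br)=C | intermediate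
21 | primary alcohol (C7–OH) from 20 | C=C(C)[C@H](OC(=O)C[C@@H]1C[C@@H](OC(=O)C1)[C@@](C)(O[Si](C)(C)C(C)(C)C)CCCO)CCC(Br)=C | intermediate
22 | C7 aldehyde | C=C(C)[C@H](OC(=O)C[C@@H]1C[C@@H](OC(=O)C1)[C@@](C)(O[Si](C)(C)C(C)(C)C)CCC=O)CCC(Br)=C | intermediate
23 | bicyclic bis-lactone, 7-hydroxy (both C7 epimers), 8-methylene, 4-O-TBS, 11-isopropenyl (1S,3R,4S,11R) | C=C1CC[C@@H](OC(=O)C[C@@H]2C[C@@H](OC(=O)C2)[C@@](C)(O[Si](C)(C)C(C)(C)C)CCC1O)C(C)=C | intermediate
24 | 7-oxo macrolactone (enone) | C=C1CC[C@@H](OC(=O)C[C@@H]2C[C@@H](OC(=O)C2)[C@@](C)(O[Si](C)(C)C(C)(C)C)CCC1=O)C(C)=C | intermediate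
25 | (7S)-hydroxy macrolactone | C=C1CC[C@@H](OC(=O)C[C@@H]2C[C@@H](OC(=O)C2)[C@@](C)(O[Si](C)(C)C(C)(C)C)CC[C@@H]1O)C(C)=C | intermediate
26 | 4,7-bis-O-TBS macrolactone (1S,3R,4S,7S,11R) | C=C1CC[C@@H](OC(=O)C[C@@H]2C[C@@H](OC(=O)C2)[C@@](C)(O[Si](C)(C)C(C)(C)C)CC[C@@H]1O[Si](C)(C)C(C)(C)C)C(C)=C | intermediate
27 | bis(trimethylsilyl ketene acetal) of 26 | C=C1CC[C@@H](O/C(O[Si](C)(C)C)=C\[C@@H]2C[C@@H](OC(O[Si](C)(C)C)=C2)[C@@](C)(O[Si](C)(C)C(C)(C)C)CC[C@@H]1O[Si](C)(C)C(C)(C)C)C(C)=C | intermediate (not isolated)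
28 | 14-membered carbocycle, C14-carboxylic acid, E-C11=C12, 8-methylene, 4,7-bis-O-TBS, δ-lactone with C15H2 (1R,3R,4S,7S,14R) | C=C1CC/C=C(\C)C[C@@H](C(O)=O)[C@@H]2C[C@@H](OC(=O)C2)[C@@](C)(O[Si](C)(C)C(C)(C)C)CC[C@@H]1O[Si](C)(C)C(C)(C)C | intermediate
29 | 2-thioxopyridin-1(2H)-yl ester of 28 | C=C1CC/C=C(\C)C[C@@H](C(=O)ON3C=CC=CC3=S)[C@@H]2C[C@@H](OC(=O)C2)[C@@](C)(O[Si](C)(C)C(C)(C)C)CC[C@@H]1O[Si](C)(C)C(C)(C)C | intermediate (not isolated)
30 | decarboxylated carbocycle (C14H2; 1R,3R,4S,7S) | C=C1CC/C=C(\C)CC[C@@H]2C[C@@H](OC(=O)C2)[C@@](C)(O[Si](C)(C)C(C)(C)C)CC[C@@H]1O[Si](C)(C)C(C)(C)C | intermediate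
31 | (15S)-15-methyl lactone, 4,7-bis-O-TBS | C=C1CC/C=C(\C)CC[C@@H]2C[C@@H](OC(=O)[C@H]2C)[C@@](C)(O[Si](C)(C)C(C)(C)C)CC[C@@H]1O[Si](C)(C)C(C)(C)C | intermediate
32 | (1R,3R,4S,7S,11E,15S)-4,7-dihydroxycembra-8(19),11-dien-16,3-olide | C=C1CC/C=C(\C)CC[C@@H]2C[C@@H](OC(=O)[C@H]2C)[C@@](C)(O)CC[C@@H]1O | intermediate
33 | (1R,3R,4S,7S,11S,12S,15S)-11,12-epoxy-4,7-dihydroxycembr-8(19)-en-16,3-olide | C=C1CC[C@@H]2O[C@@]2(C)CC[C@@H]2C[C@@H](OC(=O)[C@H]2C)[C@@](C)(O)CC[C@@H]1O | target

**Step count**
Total: 21 steps. Longest linear sequence: 18 steps (7 → 33, steps 4–21); bromodienol 6 (steps 1–3) joins at step 9.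

**Steps most likely to fail, with fallbacks**

Step 17. The macrocyclic ketene acetal may be unable to reach the chair array, may rearrange through a boat to the Z olefin, or the ester enolate may fragment before silylation. Fallback: perform the [3,3] shift before the ring exists and close the carbocycle at C7–C8 instead. Setting out from 20, the same LDA/TMSCl protocol should give, through the open-chain bis(silyl ketene acetal) F1, the open-chain (E)-γ,δ-unsaturated acid F2. Barton decarboxylation through the thiohydroxamate ester F3 gives the bromodiene lactone F4. HF·pyridine frees the primary alcohol F5 and Dess–Martin oxidation gives the aldehyde F6. The Nozaki–Hiyama–Kishi reaction (CrCl2, cat. NiCl2) then closes the 14-membered carbocycle directly to the allylic alcohol F7 (C7 epimers). Dess–Martin oxidation to the enone F8 and (R)-CBS reduction give the 7S alcohol F9, whose silylation with TBSOTf returns to the route at 30.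

Step 8. The two acetic acid arms may be discriminated poorly (4,6-trans lactone), or the acid may open the epoxide at the tertiary carbon. Fallback: let a catalyst, not the ring, tell the arms apart. The crude diacid 17 is dehydrated with Ac2O to the glutaric anhydride F10. Alcoholysis with benzyl alcohol mediated by a dimeric cinchona alkaloid ((DHQD)2AQN or its quinine-derived pseudo-enantiomer, whichever esterifies the carbonyl on the future C14 arm) gives the benzyl hemiester F11. Its single free acid opens the epoxide (PPTS) to the lactone benzyl ester F12, and hydrogenolysis (H2, Pd/C) returns to the route at 18.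

Step 7. The cuprate may attack or eliminate the epoxide instead of displacing the tosylate, and the secondary cuprate may decompose thermally. Fallback: make the C1–C2 bond before the epoxide exists. From 9, CBr4/PPh3 gives the allylic bromide F13. Coupling with cyclopent-3-en-1-ylmagnesium bromide F14 (from 12 and Mg) under Li2CuCl4 catalysis (α-selective allyl–alkyl coupling) gives the diene F15. Shi epoxidation with the L-fructose-derived ketone, selective for the trisubstituted E-olefin over the cis-cyclopentene, should give the (S,S)-epoxide and returns to the route at 15.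

**Further compounds**
F1 | step 17 | open-chain bis(trimethylsilyl ketene acetal) of 20 | C=C(C)[C@H](O/C(O[Si](C)(C)C)=C\[C@@H]1C[C@@H](OC(O[Si](C)(C)C)=C1)[C@@](C)(O[Si](C)(C)C(C)(C)C)CCCO[Si](C)(C)C(C)(C)C)CCC(Br)=C
F2 | step 17 | open-chain (E)-γ,δ-unsaturated acid (C13–C14 formed, C14–CO2H) | C=C(Br)CC/C=C(\C)C[C@@H](C(O)=O)[C@@H]1C[C@@H](OC(=O)C1)[C@@](C)(O[Si](C)(C)C(C)(C)C)CCCO[Si](C)(C)C(C)(C)C
F3 | step 17 | 2-thioxopyridin-1(2H)-yl ester of F2 | C=C(Br)CC/C=C(\C)C[C@@H](C(=O)ON2C=CC=CC2=S)[C@@H]1C[C@@H](OC(=O)C1)[C@@](C)(O[Si](C)(C)C(C)(C)C)CCCO[Si](C)(C)C(C)(C)C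
F4 | step 17 | open-chain bromodiene lactone (C14H2), bis-O-TBS | C=C(Br)CC/C=C(\C)CC[C@@H]1C[C@@H](OC(=O)C1)[C@@](C)(O[Si](C)(C)C(C)(C)C)CCCO[Si](C)(C)C(C)(C)C
F5 | step 17 | open-chain primary alcohol (C7–OH) | C=C(Br)CC/C=C(\C)CC[C@@H]1C[C@@H](OC(=O)C1)[C@@](C)(O[Si](C)(C)C(C)(C)C)CCCO
F6 | step 17 | open-chain C7 aldehyde | C=C(Br)CC/C=C(\C)CC[C@@H]1C[C@@H](OC(=O)C1)[C@@](C)(O[Si](C)(C)C(C)(C)C)CCC=O
F7 | step 17 | carbocyclic allylic alcohol (C7 epimers), 4-O-TBS | C=C1CC/C=C(\C)CC[C@@H]2C[C@@H](OC(=O)C2)[C@@](C)(O[Si](C)(C)C(C)(C)C)CCC1O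
F8 | step 17 | carbocyclic 7-oxo-8-methylene enone, 4-O-TBS | C=C1CC/C=C(\C)CC[C@@H]2C[C@@H](OC(=O)C2)[C@@](C)(O[Si](C)(C)C(C)(C)C)CCC1=O
F9 | step 17 | carbocyclic (7S)-alcohol, 4-O-TBS | C=C1CC/C=C(\C)CC[C@@H]2C[C@@H](OC(=O)C2)[C@@](C)(O[Si](C)(C)C(C)(C)C)CC[C@@H]1O
F10 | step 8 | 4-{[(2S,3S)-3-[3-(tert-butyldimethylsilyloxy)propyl]-3-methyloxiran-2-yl]methyl}dihydropyran-2,6-dione | O=C1CC(CC(=O)O1)C[C@@H]1O[C@@]1(C)CCCO[Si](C)(C)C(C)(C)C
F11 | step 8 | monobenzyl ester of 17 (ester on the future C14 arm) | O=C(OCc1ccccc1)C[C@@H](CC(O)=O)C[C@@H]1O[C@@]1(C)CCCO[Si](C)(C)C(C)(C)C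
F12 | step 8 | benzyl ester of 18 | O=C(OCc1ccccc1)C[C@@H]1C[C@@H](OC(=O)C1)[C@@](C)(O)CCCO[Si](C)(C)C(C)(C)C
F13 | step 7 | (2E)-1-bromo-6-(tert-butyldimethylsilyloxy)-3-methylhex-2-ene | BrC/C=C(\C)CCCO[Si](C)(C)C(C)(C)C
F14 | step 7 | cyclopent-3-en-1-ylmagnesium bromide | Br[Mg]C1CC=CC1
F15 | step 7 | (E)-tert-butyl{[6-(cyclopent-3-en-1-yl)-4-methylhex-4-en-1-yl]oxy}dimethylsilane | C1=CCC(C1)C/C=C(\C)CCCO[Si](C)(C)C(C)(C)C
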